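The vessel was closed, stirred and isothermal at 25 °C, and I had followed it for 72.0 h before anyone acted on it.

| flask | starting material | partner | catalyst | temperature | remark | time |
|---|---|---|---|---|---|---|
| east | 20 mM | 1.5 equiv | 10 mol% | 25 °C | the very flask that is asked about, followed so far |  |
| north-east | 20 mM | 1.5 equiv | 10 mol% | 31 °C | run made earlier |  |
| flask | 20 mM | 1.50 equiv | 10 mol% | 25 °C |  | 5.0 d |

| run | time / h | product / % |
|---|---|---|
| east | 4.00 | 30.0 |
| east | 12.0 | 30.9 |
| east | 20.0 | 32.0 |
| east | 30.0 | 30.8 |
| east | 40.0 | 31.2 |
| east | 60.0 | 32.2 |
| east | 72.0 | 30.5 |
| north-east | 4.00 | 22.5 |
| north-east | 12.0 | 24.1 |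
| north-east | 20.0 | 24.2 |
| north-east | 30.0 | 23.9 |
| north-east | 40.0 | 22.7 |
| north-east | 60.0 | 23.2 |
| north-east | 72.0 | 22.0 |

(scatter of a reading: 1 percentage point)

- larch: at 5.0 d add catalyst, 100% of the amount charged, then wait 5.0 d
- birch: change nothing and wait 5.0 d more
- elm: at 5.0 d take out 90% of the product then present, then wait 5.0 d
- cedar: at 5.0 d raise the temperature by 25 K, then wait 5.0 d
- alder: at 5.0 d add partner, 100% of the amount charged, then wait 5.0 d

- product taken out counts as made
- the earlier runs were read with a standard deviation of 1 percentage point
- steps that have been proposed: starting material + partner + catalyst -> product + catalyst; partner -> decomposed reagent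
- additions bring no volume worth counting

- product, in percent of the starting material first charged, at 5.0 d
- the option that brings most further product ("none" if no option brings more than 2 percentage points) (larch / birch / elm / cedar / alder / none)
- product present, with what was taken out counted in, in percent of the starting material first charged, after elm
- product present, with what was taken out counted in, in percent of the starting material first charged, after alder

I read the east flask by its rate. Product averaged 0.0750 h⁻¹ of the starting charge over the first 4.00 h. From there to 72.0 h it moved 0.5 percentage points, less than the scatter, so I took the mean of the readings, 31.1%, as the stopping point.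

Two factors could slow the coupling. Starting material in the east flask stood at 68.9% of its charge, so even a first-order dependence on it would cut the rate by that factor and no further, yet the rate fell far more than that. I therefore put the stop on the partner. I took both proposed steps in proportion to partner, so its decay cancels from their ratio. Each portion of partner then splits the same way provided the coupling does not follow starting material, and readings at one starting charge do not show whether it does.

I named that split the loss ratio, a selectivity factor: the rate of partner loss over the rate of coupling. Counting the whole charge as consumed, it reads 3.83 in the east flask. The warmer north-east run reads 5.46, higher.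

I committed to holding the ratio through a second dose. Alder then buys another 31.1%, making 62.2%. Larch, birch, cedar and elm add no partner, so I gave them no gain and left elm at 31.1%.

The forecast gave 31.1% for now, alder as best, 31.1% after elm and 53.5% after alder, within 47% to 56.5%, saying “I favour partner exhaustion”. We parted on alder, where my figure stood higher by 8.7 points.

The flask gave 31.5% now, 31.5% after elm, 62.7% after alder, and alder as best.

    starting material + partner + catalyst → product + catalyst, rate k1*[starting material]*[partner]*[catalyst]/(1 + ([starting material]/sat1)) (0.270 mM, k = 3.40 × 10⁵ M⁻² h⁻¹, Ea = 39.0 kJ mol⁻¹)
    partner → decomposed reagent (k = 0.680 h⁻¹, Ea = 87.0 kJ mol⁻¹)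
    (constants at 25 °C)

The second dose brought 31 points on top of the first's 31.5%, which read the same way is a loss ratio of 3.80 for that dose in this flask. For the same flask with 6 mol% of catalyst, I scaled the ratio inversely with loading to 6.38, which gives 20.3% product; that flask gave 20.6%. The east flask had come to rest: left ten times as long, to 1200 h, it held 68.5% starting material, 0% partner and 31.5% product.

All runs are calculated for an exercise; the scatter is artificial.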